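I began from a ratio: how fast the chain takes substrate, over how fast target is lost once made.

| flask | substrate | reagent | initiator | remark | time |
|---|---|---|---|---|---|
| red | 0.050 M | 1.50 equiv | 5 mol% | a single well-mixed tank run continuously and read at steady state, 3.0 h in it on average |  |
| green | 0.050 M (fed, over 2.40 h) | 1.50 equiv | 5 mol% | a stirred flask in which substrate is dosed at a steady rate over 2.40 h without added volume, worked up at 3.0 h | 3.0 h |
| ochre | 0.050 M | 1.50 equiv (fed, over 2.40 h) | 5 mol% | all but reagent at the start; reagent goes in evenly over 2.40 h, the run ends at 3.0 h | 3.0 h |
| grey | 0.050 M | 1.50 equiv | 5 mol% | everything together in a closed stirred flask, run for 3.0 h | 3.0 h |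

    initiator → 2 initiating radical (k1 = 9.6 × 10⁻⁴ min⁻¹)
    substrate + initiating radical → capped initiator + first chain carrier (k2 = 1.3 × 10⁶ M⁻¹ s⁻¹)
    reagent + first chain carrier → target + second chain carrier (k3 = 15000 M⁻¹ s⁻¹)
    substrate + second chain carrier → by-product + first chain carrier (k4 = 43000 M⁻¹ s⁻¹)
    2 second chain carrier → ended chains (k5 = 4.1 × 10⁸ M⁻¹ s⁻¹)
    target → over-reaction product (k6 = 0.012 min⁻¹)
    target ⇌ isomer of the product (K7 = 1.8, k7 = 0.0020 min⁻¹)

- a step written with two of one species runs at k times the square of its concentration and takes two of it each time
- the stated concentrations are those of everything mixed, before any reaction; amounts are the same in each set-up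
- the feed brings no volume worth counting
- run time (green): 3.0 h

- the set-up with the highest amount of target at the outlet or at the end, in percent of the substrate put in ("none" if the first two lie within 2 percentage points) (red / green / ochre / grey / none)
- amount of target at the outlet or at the end, in percent of the substrate put in, red
- amount of target at the outlet or at the end, in percent of the substrate put in, green
- amount of target at the outlet or at the end, in percent of the substrate put in, ochre
- amount of target at the outlet or at the end, in percent of the substrate put in, grey

With 0.00250 M of initiator, radicals started at 4.80 × 10⁻⁶ M min⁻¹. I set that equal to the loss of second chain carrier by step 5's pairing, which put this carrier near 9.88 × 10⁻⁹ M. Substrate then went at a pseudo-first-order constant c, its rate constant with the second chain carrier times that level: 0.0255 min⁻¹. Target left by its two exits at L, their forward constants summed: 0.0140 min⁻¹. The ratio c/L was 1.82.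

I took the settings in turn. The initiator loading stands under a square root in c, so the ratio moves slowly with it. In grey, substrate and target run in series: I reckoned the peak of target at 52.2 min, before the end, and 15.6% left at 180 min.

The reagent appears nowhere in c. Dosed in ochre, it arrives at 5.21 × 10⁻⁴ M min⁻¹, less than the chain's opening draw of 0.00127 M min⁻¹, so at first it is the limiting reagent. That lasts until substrate falls to 0.0204 M, where draw equals feed. I put no yield on ochre.

The substrate dose gave the crossing I carried. In green the feed is F, 3.47 × 10⁻⁴ M min⁻¹, and the standing level S is the substrate concentration at which the chain takes it as fast as the feed brings it, F/c: 0.0136 M. The approach takes about 39.2 min, shorter than the dose, so target forms at the feed's pace and late. Solving the dose and its tail gave me 34.1%.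

For red, the tank, taking c as at the start and 180 min as the average stay, I got 23.3%.

The forecast chose green: 23.4% for red, 34.5% for green, 19% for ochre, 16.5% for grey, holding that “the yield depends mainly on how late the target is formed, and dosing substrate makes it latest”. My figures lay slightly lower than its figures.

| Set-up | Target in the flask |
|---|---|
| red | 23.5% |
| green | 34.0% |
| ochre | 19.2% |
| grey | 16.4% |

The flask put green first, at 34.0%. Substrate in green reached a highest reading of 0.0138 M, beside the standing level S of 0.0136 M. With the same charge dosed over 54.0 min, F/c rose to 0.0363 M, but that dose lasted 1.38 times 1/c, fewer than the 3.67 in green, so by my reckoning substrate did not reach that level and stood near 0.0272 M when the dose stopped, 54.3% of the charge against 27.3% for S in green. That shorter dose ended with 22.5% of target.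

The numbers are made up; no experiment stands behind them.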